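Ring A is cut at C8–C8a and C6–C7 into a four-carbon vinylketene (C8a, C4a, C5, C6) and a two-carbon ynol ether (C7, C8). Heating cyclobutenone 7, which carries the C6 prenyl group and a silyloxy group at the future C5, with methoxyalkyne 11 should build the pentasubstituted ring in one operation, with the C7 methoxy group between the prenylated C6 and C8 and hydrogen only at C4a. The step exploits the alternating oxygen/prenyl pattern of ring A and its local symmetry about the C4a–C7 axis, which makes O5 and O8a equivalent. Formylation at C4a, chromone closure of ring C and rhodium-catalysed asymmetric arylation at C2 complete the flavanone.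

Key step: step 4

Remark: positions are given in flavanone numbering; ketene is made by pyrolysis of acetone directly before use; LiTMP = lithium 2,2,6,6-tetramethylpiperidide; MeO-F12-BIPHEP = 6,6'-dimethoxy-2,2'-bis[bis(3,4,5-trifluorophenyl)phosphino]-1,1'-biphenyl; the (S) ligand in step 8 is chosen by analogy, and the (R) ligand would be taken if the sense of induction proves opposite.

Step 1
Reactants: 1 ethyl 4-methylpent-3-enoate
Product: 4 triisopropyl[(5-methylhex-4-en-1-yn-1-yl)oxy]silane, via dibromoketone lithium enolate 2 (not isolated), via lithium ynolate 3 (not isolated)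
Conditions: CH2Br2, LiTMP, THF, −78 °C, then 1; LiHMDS, −78 °C; n-BuLi, −78 → 25 °C; i-Pr3SiCl, −78 → 0 °C
Reagents that add atoms: dibromomethane BrCBr; triisopropylsilyl chloride CC(C)[Si](Cl)(C(C)C)C(C)C
Why: Kowalski ester homologation, in which LiCHBr2 adds to the ester, the dibromo enolate undergoes Br–Li exchange and 1,2-shift of the prenyl group to the ynolate, and the bulky silyl chloride traps the ynolate on oxygen.

Step 2
Reactants: 4 triisopropyl[(5-methylhex-4-en-1-yn-1-yl)oxy]silane; 5 acetone
Product: 7 2-(3-methylbut-2-en-1-yl)-3-[(triisopropylsilyl)oxy]cyclobut-2-en-1-one, via ketene 6 (not isolated)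
Conditions: pyrolysis of 5 at about 700 °C (ketene lamp); ketene stream passed into 4, MeCN, 0 → 20 °C
Reagents that add atoms: none
Why: Thermal ketene–ynol ether [2+2] cycloaddition, in which the nucleophilic prenyl-bearing alkyne carbon bonds to the ketene carbonyl carbon, so that the prenyl group ends up at C2 and the silyloxy group at C3 of the cyclobutenone.

Step 3
Reactants: 8 chloroacetaldehyde dimethyl acetal; 9 prenyl bromide (1-bromo-3-methylbut-2-ene)
Product: 11 1-methoxy-5-methylhex-4-en-1-yne, via lithium methoxyacetylide 10 (not isolated)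
Conditions: LiNEt2 (3.2 equiv), THF, −78 → 0 °C; then 9, DMPU, −78 → 20 °C
Reagents that add atoms: none
Why: Two base-induced E2 eliminations (methanol, then HCl) and deprotonation give the alkoxyacetylide, which is alkylated by SN2 attack at the unhindered primary carbon of the allylic bromide.

Step 4
Reactants: 7 2-(3-methylbut-2-en-1-yl)-3-[(triisopropylsilyl)oxy]cyclobut-2-en-1-one; 11 1-methoxy-5-methylhex-4-en-1-yne
Product: 16 3-methoxy-2,4-bis(3-methylbut-2-en-1-yl)-5-[(triisopropylsilyl)oxy]phenol, via vinylketene 12 (not isolated), via vinylcyclobutenone adduct 13 (not isolated), via dienylketene 14 (not isolated), via cyclohexadienone 15 (not isolated)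
Conditions: 11 (1.5 equiv), toluene, 80 → 110 °C, sealed tube, slow addition of 7
Reagents that add atoms: none
Why: Thermal 4π ring opening of 7 gives vinylketene 12, whose ketene C=C bond adds [2+2] to the electron-rich alkyne of 11 to give 13 with formation of the C8a–C8 and C6–C7 bonds, and 13 opens in a second 4π step to dienylketene 14. This is a Danheiser benzannulation of a cyclobutenone with an alkoxyalkyne, closely related to the known capture of vinylketenes by silyl ynol ethers. Ring A closes by thermal 6π electrocyclisation of 14, which rejoins C8a to C4a, and enolisation of cyclohexadienone 15 gives the phenol; no stereocentre is formed. The selectivity needed is the orientation of the ketene–alkyne [2+2] step, and the polarisation of the ynol ether secures it: its nucleophilic prenyl-bearing carbon bonds to the electrophilic ketene carbonyl carbon, so the methoxy carbon lands between the two prenylated carbons. Because ring A is symmetric about the C4a–C7 axis it does not matter which flanking oxygen keeps the silyl group, and the methoxy ynol ether, lacking a β-hydrogen on oxygen, cannot fragment by retro-ene loss of an alkene at this temperature.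

Step 5
Reactants: 16 3-methoxy-2,4-bis(3-methylbut-2-en-1-yl)-5-[(triisopropylsilyl)oxy]phenol
Product: 17 2-hydroxy-4-methoxy-3,5-bis(3-methylbut-2-en-1-yl)-6-[(triisopropylsilyl)oxy]benzaldehyde
Conditions: MgCl2, Et3N, (CH2O)n, THF, reflux
Reagents that add atoms: paraformaldehyde (reacts as formaldehyde) C=O
Why: Casnati–Skattebøl ortho-formylation, in which the magnesium phenoxide delivers formaldehyde to the only free ring carbon (C4a) and a second formaldehyde oxidises the hydroxymethyl intermediate by hydride transfer, under basic conditions that spare the acid-sensitive ortho-prenylphenol and the silyl ether.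

Step 6
Reactants: 17 2-hydroxy-4-methoxy-3,5-bis(3-methylbut-2-en-1-yl)-6-[(triisopropylsilyl)oxy]benzaldehyde
Product: 18 1-{2-hydroxy-4-methoxy-3,5-bis(3-methylbut-2-en-1-yl)-6-[(triisopropylsilyl)oxy]phenyl}prop-2-yn-1-ol (racemic)
Conditions: HC≡CMgBr (3 equiv), THF, 0 °C; aq NH4Cl; crude product used directly
Reagents that add atoms: ethynylmagnesium bromide C#C[Mg]Br
Why: Grignard 1,2-addition to the aldehyde after deprotonation of the phenol, with the covalent magnesium alkoxide and low temperature keeping the silyl group on its phenol oxygen; the carbinol centre is of no consequence because it is oxidised in step 7.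

Step 7
Reactants: 18 1-{2-hydroxy-4-methoxy-3,5-bis(3-methylbut-2-en-1-yl)-6-[(triisopropylsilyl)oxy]phenyl}prop-2-yn-1-ol
Product: 20 7-methoxy-6,8-bis(3-methylbut-2-en-1-yl)-5-[(triisopropylsilyl)oxy]-4H-chromen-4-one, via ynone 19 (not isolated)
Conditions: MnO2, CH2Cl2, 20 °C; filtration; DABCO (20 mol %), 20 °C
Reagents that add atoms: none
Why: MnO2 oxidation of the benzylic–propargylic alcohol gives the ortho-hydroxyaryl ynone, and amine-catalysed 6-endo-dig oxa-Michael addition of the free phenol oxygen (the future O1) to the alkyne terminus closes ring C as the chromone.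

Step 8
Reactants: 20 7-methoxy-6,8-bis(3-methylbut-2-en-1-yl)-5-[(triisopropylsilyl)oxy]-4H-chromen-4-one; 21 (4-hydroxy-3-methoxyphenyl)boronic acid
Product: 22 (2S)-2-(4-hydroxy-3-methoxyphenyl)-7-methoxy-6,8-bis(3-methylbut-2-en-1-yl)-5-[(triisopropylsilyl)oxy]-2,3-dihydro-4H-chromen-4-one
Conditions: 21 (2.5 equiv), [Rh(OH)((S)-MeO-F12-BIPHEP)]2 (3 mol % Rh), toluene/H2O, 25 °C
Reagents that add atoms: none
Why: Hayashi–Miyaura-type rhodium-catalysed asymmetric 1,4-addition, in which the aryl–rhodium species inserts the chromone C2=C3 bond on the face selected by the electron-poor biaryl bisphosphine (the (S) ligand should give 2S by analogy with (S)-BINAP additions to cyclohexenone), while the neutral hydroxo catalyst at room temperature avoids base-induced ring opening and tolerates the phenol of 21, which is no more acidic than the boronic acid itself.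

Step 9
Reactants: 22 (2S)-2-(4-hydroxy-3-methoxyphenyl)-7-methoxy-6,8-bis(3-methylbut-2-en-1-yl)-5-[(triisopropylsilyl)oxy]-2,3-dihydro-4H-chromen-4-one
Product: 23 (2S)-5-hydroxy-2-(4-hydroxy-3-methoxyphenyl)-7-methoxy-6,8-bis(3-methylbut-2-en-1-yl)-2,3-dihydro-4H-chromen-4-one
Conditions: TBAF, AcOH (1:1), THF, 0 °C
Reagents that add atoms: none
Why: Fluoride cleavage of the aryl silyl ether, buffered with acetic acid so that neither base-promoted retro-oxa-Michael racemisation at C2 nor acid-promoted cyclisation of the 5-hydroxyl onto the C6 prenyl group should occur.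

Compound list
1 | ethyl 4-methylpent-3-enoate | CCOC(=O)CC=C(C)C | starting material
2 | lithium 1,1-dibromo-5-methylhexa-1,4-dien-2-olate | [Li+].[O-]C(CC=C(C)C)=C(Br)Br | intermediate (not isolated)
3 | lithium 5-methylhex-4-en-1-yn-1-olate | [Li+].[O-]C#CCC=C(C)C | intermediate (not isolated)
4 | triisopropyl[(5-methylhex-4-en-1-yn-1-yl)oxy]silane | CC(C)=CCC#CO[Si](C(C)C)(C(C)C)C(C)C | intermediate
5 | acetone | CC(C)=O | starting material
6 | ketene | C=C=O | intermediate (not isolated)
7 | 2-(3-methylbut-2-en-1-yl)-3-[(triisopropylsilyl)oxy]cyclobut-2-en-1-one | O=C1CC(O[Si](C(C)C)(C(C)C)C(C)C)=C1CC=C(C)C | intermediate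
8 | chloroacetaldehyde dimethyl acetal (2-chloro-1,1-dimethoxyethane) | COC(CCl)OC | starting material
9 | prenyl bromide (1-bromo-3-methylbut-2-ene) | CC(C)=CCBr | starting material
10 | lithium methoxyacetylide | [Li+].[C-]#COC | intermediate (not isolated)
11 | 1-methoxy-5-methylhex-4-en-1-yne | COC#CCC=C(C)C | intermediate
12 | 2-(3-methylbut-2-en-1-yl)-3-[(triisopropylsilyl)oxy]buta-1,3-dien-1-one | O=C=C(CC=C(C)C)C(=C)O[Si](C(C)C)(C(C)C)C(C)C | intermediate (not isolated)
13 | 3-methoxy-2,4-bis(3-methylbut-2-en-1-yl)-4-{1-[(triisopropylsilyl)oxy]ethenyl}cyclobut-2-en-1-one (racemic) | O=C1C(CC=C(C)C)=C(OC)C1(CC=C(C)C)C(=C)O[Si](C(C)C)(C(C)C)C(C)C | intermediate (not isolated)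
14 | (3E)-3-methoxy-2,4-bis(3-methylbut-2-en-1-yl)-5-[(triisopropylsilyl)oxy]hexa-1,3,5-trien-1-one | O=C=C(CC=C(C)C)/C(OC)=C(CC=C(C)C)\C(=C)O[Si](C(C)C)(C(C)C)C(C)C | intermediate (not isolated)
15 | 3-methoxy-2,4-bis(3-methylbut-2-en-1-yl)-5-[(triisopropylsilyl)oxy]cyclohexa-2,4-dien-1-one | O=C1CC(O[Si](C(C)C)(C(C)C)C(C)C)=C(CC=C(C)C)C(OC)=C1CC=C(C)C | intermediate (not isolated)
16 | 3-methoxy-2,4-bis(3-methylbut-2-en-1-yl)-5-[(triisopropylsilyl)oxy]phenol | Oc1cc(O[Si](C(C)C)(C(C)C)C(C)C)c(CC=C(C)C)c(OC)c1CC=C(C)C | intermediate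
17 | 2-hydroxy-4-methoxy-3,5-bis(3-methylbut-2-en-1-yl)-6-[(triisopropylsilyl)oxy]benzaldehyde | O=Cc1c(O)c(CC=C(C)C)c(OC)c(CC=C(C)C)c1O[Si](C(C)C)(C(C)C)C(C)C | intermediate
18 | 1-{2-hydroxy-4-methoxy-3,5-bis(3-methylbut-2-en-1-yl)-6-[(triisopropylsilyl)oxy]phenyl}prop-2-yn-1-ol (racemic) | C#CC(O)c1c(O)c(CC=C(C)C)c(OC)c(CC=C(C)C)c1O[Si](C(C)C)(C(C)C)C(C)C | intermediate
19 | 1-{2-hydroxy-4-methoxy-3,5-bis(3-methylbut-2-en-1-yl)-6-[(triisopropylsilyl)oxy]phenyl}prop-2-yn-1-one | C#CC(=O)c1c(O)c(CC=C(C)C)c(OC)c(CC=C(C)C)c1O[Si](C(C)C)(C(C)C)C(C)C | intermediate (not isolated)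
20 | 7-methoxy-6,8-bis(3-methylbut-2-en-1-yl)-5-[(triisopropylsilyl)oxy]-4H-chromen-4-one | O=c1ccoc2c(CC=C(C)C)c(OC)c(CC=C(C)C)c(O[Si](C(C)C)(C(C)C)C(C)C)c12 | intermediate
21 | (4-hydroxy-3-methoxyphenyl)boronic acid | COc1cc(B(O)O)ccc1O | starting material
22 | (2S)-2-(4-hydroxy-3-methoxyphenyl)-7-methoxy-6,8-bis(3-methylbut-2-en-1-yl)-5-[(triisopropylsilyl)oxy]-2,3-dihydro-4H-chromen-4-one | COc1cc([C@@H]2CC(=O)c3c(O[Si](C(C)C)(C(C)C)C(C)C)c(CC=C(C)C)c(OC)c(CC=C(C)C)c3O2)ccc1O | intermediate
23 | (2S)-5-hydroxy-2-(4-hydroxy-3-methoxyphenyl)-7-methoxy-6,8-bis(3-methylbut-2-en-1-yl)-2,3-dihydro-4H-chromen-4-one (CNP0260843.1) | COc1cc([C@@H]2CC(=O)c3c(O)c(CC=C(C)C)c(OC)c(CC=C(C)C)c3O2)ccc1O | target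

Total step count: 9. Longest linear sequence: 8 steps (steps 1, 2, 4, 5, 6, 7, 8 and 9, from ester 1).

Steps most likely to fail

Step 4. Capture of the silyloxy-substituted vinylketene by the ynol ether may lose out to ketene dimerisation, to O-acylation of the phenol already formed, or to loss of the silyl group at the temperature needed for ring opening. The fallback sets out from prenyl bromide 9 and rejoins the route at aldehyde 17, so that ring A is bought instead of built. Twofold C-prenylation of commercial 2,4,6-trihydroxybenzaldehyde with 9 (aq KOH, 0 °C) would give 2,4,6-trihydroxy-3,5-bis(3-methylbut-2-en-1-yl)benzaldehyde F1. Methylation of the hydroxyl para to the formyl group, the only one that cannot chelate the carbonyl oxygen (MeI, 1 equiv, K2CO3, acetone), would give 2,6-dihydroxy-4-methoxy-3,5-bis(3-methylbut-2-en-1-yl)benzaldehyde F2. Monosilylation of its two equivalent hydroxyls (i-Pr3SiOTf, 1 equiv, 2,6-lutidine, CH2Cl2, −78 °C) would give 17. This path trades the connectivity control of the benzannulation for the usual C- versus O-alkylation and over-alkylation problems of phloroglucinol prenylation.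

Step 8. Aryl transfer to the hindered, electron-rich chromone may be slower than protodeboronation of the electron-rich boronic acid, or the rhodium enolate may open ring C, which would lower conversion and enantiomeric purity. The fallback sets out from aldehyde 17 and rejoins the route at 22, setting C2 by O1–C2 bond formation instead of C2–aryl bond formation. Addition of MeMgBr (THF, 0 °C) would give 1-{2-hydroxy-4-methoxy-3,5-bis(3-methylbut-2-en-1-yl)-6-[(triisopropylsilyl)oxy]phenyl}ethan-1-ol F3, and MnO2 oxidation would give the corresponding acetophenone F4. Claisen–Schmidt condensation with commercial 4-(allyloxy)-3-methoxybenzaldehyde (KOH, EtOH, 0 → 20 °C) would give the (E)-2'-hydroxychalcone F5. Intramolecular oxa-Michael addition under a cinchona-alkaloid-derived bifunctional thiourea (quinine or quinidine series chosen for the 2S sense, toluene, with enrichment by crystallisation if needed) would give the (2S)-4'-O-allyl flavanone F6. Allyl transfer to morpholine with Pd(PPh3)4 (THF, 20 °C) would then give 22.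

Step 1. The carbenoid or the amide base may deprotonate the acidic allylic α-position of the β,γ-unsaturated ester instead of adding to its carbonyl group, so that the ester is returned or isomerised into conjugation. The fallback sets out from prenyl bromide 9 and rejoins the route at silyl ynol ether 4. Copper-catalysed coupling with ethynylmagnesium bromide (CuCl cat., THF) would give 5-methylhex-4-en-1-yne F7. Deprotonation with LiHMDS, oxygenation of the acetylide with t-BuOOLi (THF, −78 → 0 °C) and O-silylation of the resulting ynolate with i-Pr3SiOTf would give 4.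

Further compounds
F1 | step 4 | 2,4,6-trihydroxy-3,5-bis(3-methylbut-2-en-1-yl)benzaldehyde | O=Cc1c(O)c(CC=C(C)C)c(O)c(CC=C(C)C)c1O
F2 | step 4 | 2,6-dihydroxy-4-methoxy-3,5-bis(3-methylbut-2-en-1-yl)benzaldehyde | O=Cc1c(O)c(CC=C(C)C)c(OC)c(CC=C(C)C)c1O
F3 | step 8 | 1-{2-hydroxy-4-methoxy-3,5-bis(3-methylbut-2-en-1-yl)-6-[(triisopropylsilyl)oxy]phenyl}ethan-1-ol (racemic) | CC(O)c1c(O)c(CC=C(C)C)c(OC)c(CC=C(C)C)c1O[Si](C(C)C)(C(C)C)C(C)C
F4 | step 8 | 1-{2-hydroxy-4-methoxy-3,5-bis(3-methylbut-2-en-1-yl)-6-[(triisopropylsilyl)oxy]phenyl}ethan-1-one | CC(=O)c1c(O)c(CC=C(C)C)c(OC)c(CC=C(C)C)c1O[Si](C(C)C)(C(C)C)C(C)C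
F5 | step 8 | (E)-3-[4-(allyloxy)-3-methoxyphenyl]-1-{2-hydroxy-4-methoxy-3,5-bis(3-methylbut-2-en-1-yl)-6-[(triisopropylsilyl)oxy]phenyl}prop-2-en-1-one | C=CCOc1ccc(/C=C/C(=O)c2c(O)c(CC=C(C)C)c(OC)c(CC=C(C)C)c2O[Si](C(C)C)(C(C)C)C(C)C)cc1OC
F6 | step 8 | (2S)-2-[4-(allyloxy)-3-methoxyphenyl]-7-methoxy-6,8-bis(3-methylbut-2-en-1-yl)-5-[(triisopropylsilyl)oxy]-2,3-dihydro-4H-chromen-4-one | C=CCOc1ccc([C@@H]2CC(=O)c3c(O[Si](C(C)C)(C(C)C)C(C)C)c(CC=C(C)C)c(OC)c(CC=C(C)C)c3O2)cc1OC
F7 | step 1 | 5-methylhex-4-en-1-yne | C#CCC=C(C)C
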